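What stands in the flask at 30 h: how much target, and what, if anything, has stopped it?

all flasks: free catalyst 0.12 mol%
- dusk: substrate 11 mM; partner 1.05 equiv; run made earlier
- spring: substrate 24 mM; partner 1.05 equiv; run made earlier
- dawn: substrate 16 mM; partner 0.53 equiv; run made earlier
- flask: substrate 16 mM; partner 1.05 equiv; time 30 h

| run | time / h | target / % |
|---|---|---|
| dusk | 6.00 | 36.1 |
| dusk | 12.0 | 40.0 |
| dusk | 20.0 | 38.8 |
| dusk | 25.0 | 41.2 |
| dusk | 30.0 | 39.0 |
| spring | 2.50 | 38.4 |
| spring | 5.00 | 52.6 |
| spring | 8.00 | 54.4 |
| spring | 15.0 | 54.0 |
| spring | 30.0 | 55.5 |
| dawn | 2.50 | 22.4 |
| dawn | 5.00 | 29.3 |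
| dawn | 8.00 | 31.5 |
| dawn | 15.0 | 29.2 |
| dawn | 30.0 | 27.6 |

(readings scatter by 1 percentage point)

- at 30 h, what has stopped the reaction, if anything has (it is still moving / forward and back rates have come level / all of the substrate has reacted / no working catalyst is left / the partner has run out first)
- how much target there is at 30 h, in percent of the substrate charged

- the earlier runs were read with a standard deviation of 1 percentage point
- reactions considered so far: free catalyst -> spent catalyst; substrate + catalyst intermediate A <-> catalyst intermediate B; catalyst intermediate C -> free catalyst + target; partner + free catalyst -> catalyst intermediate A; partner -> decomposed reagent; catalyst intermediate B <-> catalyst intermediate C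
- the reaction counts as stopped when no species that holds the substrate changes by six tenths of a point or more over the second half of the time

We first ask which given numbers must be known well. Time looks harmless: spring reads 54.4% at 8.00 h and 55.5% at 30.0 h, a gap of 1.1 percentage points against a scatter of 1 point. Partner matters: dawn, with about half the flask's equivalents, has a mean plateau reading of 29.4%. Substrate matters too: at the flask's equivalents, the plateau reads 39.8% in dusk and 54.6% in spring. The loading is 0.12 mol% in the flask and in the runs, so these readings say nothing of it.

We take the partner as limiting reagent, its charge split between target and decomposed reagent. In fractions of the substrate charge, the split reads 0.609 in dusk and 1.08 in spring, but 1.25 in dawn, so we stay at the flask's equivalents. A power law in substrate, exponent 0.740, gives the flask 0.804, our partner selectivity factor, target formed per partner decomposed. That makes 46.8% target.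

The forecast says the partner has run out first and 46%, reading the plateaus as “partner being lost to decomposition in competition with productive turnover”; our figure differs by 0.80 points.

The simulation of the flask answers that the partner has run out first: at 30 h partner stands at 0% of its charge, substrate at 53.4% and target at 46.6%.

free catalyst → spent catalyst (k = 1.11 × 10⁻⁷ s⁻¹); substrate + catalyst intermediate A ⇌ catalyst intermediate B (K = 27.1 M⁻¹, k = 11.7 M⁻¹ s⁻¹); catalyst intermediate C → free catalyst + target (k = 0.437 s⁻¹); partner + free catalyst → catalyst intermediate A (k = 12.3 M⁻¹ s⁻¹); partner → decomposed reagent (k = 8.72 × 10⁻⁵ s⁻¹); catalyst intermediate B ⇌ catalyst intermediate C (K = 0.538, k = 1.65 s⁻¹) Target per decomposed reagent in the flask comes to 0.797, against our 0.804. In a neighbouring flask, the same recipe with 0.600 of the flask's substrate charge, the factor scales to 0.551, and splitting 1.05 equiv of partner gives 37.3% target; that neighbour stands at 36.8%, with partner at 0% of its charge.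

The numbers in the tables stem from a simulated flask from invented constants; noise was put on by code.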